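**Remarks on the chemistry (assumptions).** The target is treated as the 4-hydroxy-2-pyranone tautomer, and rotation about the C2–C1' bond is taken as free, so no stereochemical element has to be set. The oxygen of the ynol ether carries a methyl group and not an ethyl group, because an O-ethyl alkynyl ether loses ethylene by a retro-ene reaction near 120 °C, below the temperature the cycloaddition is expected to need.

## Analysis of the target

Target 23 consists of three blocks: a 7-hydroxy-5-methylchromone (benzo ring A, pyranone ring B), a resorcinol ring C bonded through C1' to chromone C2, and a 4-hydroxy-2-pyranone ring D that hangs from C6' of ring C through one CH2 group. There is no stereocenter. The C2–C1' axis is flanked on the chromone side only by O1 and C3–H and is not expected to be configurationally stable. Sensitive groups are the 4-hydroxy-2-pyranone (lactone opened by hydroxide or alkoxide, C3'' nucleophilic), the chromone (C2 a Michael acceptor, ring B opened by strong base), the CH2 bridge (acidic through vinylogous activation by ring D) and four acidic hydroxyl groups. The difficulty is ring C: it is 1,2,3,5-tetrasubstituted, its bond to C2 lies between two ortho substituents, and an open-chain precursor of ring D built late would be prone to aldol and Claisen cyclizations. The feature the route rests on is that C3', C4' (with its oxygen), C5', C6', the CH2 bridge and all of ring D are two triketide units on one carbon. A symmetric methylene-bridged bis(4-methoxy-2-pyranone) therefore holds ring D in one ring and the C3'–C6' diene of ring C in the other. A two-carbon alkyne that carries C1' (with the chromone) and C2' (with its oxygen) completes ring C.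

## Retrosynthetic reasoning

**23 to 22.** The four O–H groups of 23 are taken back to O–CH3 groups. Methyl is the only group that suits all four positions: two of them arise from methoxypyranone oxygens and one from the ynol ether oxygen. One Lewis-acid ether cleavage at the end has to remove them all without touching the lactone or the chromone.

**22 to 10 and 20 (through 21).** Ring C is cut at C2'–C3' and C1'–C6'. These cuts, and no others, leave C3'–C6' as the diene of a 2-pyranone whose C6 already carries the CH2 bridge and ring D, and leave C1'–C2' as an alkyne. Reinstating the O–C(=O) bridge between C3' and C6' gives adduct 21 and, behind it, bis-pyranone 10 and ynol ether 20. The gain is that the hindered C2–C1' bond is never made by a coupling, ring D is complete before the key step, and 10 is symmetric, so no choice between its two rings arises. The forward reaction must join pyranone C3 to the oxygen-bearing alkyne carbon and pyranone C6 to the chromone-bearing carbon, and then expel the bridge.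

**Choice of the group on the alkyne oxygen.** The polarization that directs the cycloaddition requires an oxygen on the distal alkyne carbon. An O-ethyl group would be the most convenient, but it would be lost as an alkene by a retro-ene reaction at the temperature that sluggish 4-alkoxy-2-pyranones need. A methyl group has no beta hydrogen, so 20 is the O-methyl compound.

**10 to 1.** Compound 10 is taken back by O-demethylation to 9, whose hydroxypyranone ring is opened at the lactone C–O bond to acylketene 8, the cycloreversion product of keto-dioxinone 7. Cutting the C–C bond between the ketone carbon and the dioxinone CH2 of 7 gives acid chloride 4 and dienolate 6 of dioxinone 5. Acid chloride 4 comes from acid 3, and 3 from carboxylation of lateral anion 2 of the commercial pyranone 1. Each forward step is a standard polyketide homologation, and the first pyranone ring is bought ready-made.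

**20 to 16 and 19.** The C2–C(sp) bond of 20 is cut to 2-iodochromone 16 and alkynylstannane 19. A tin reagent is chosen because it can be purified free of secondary amine, which would add to both 16 and 20.

**16 to 11, and 19 to 17.** Iodide 16 comes from chromone 14 by C2 metalation (zinc species 15) and iodination. Chromone 14 is opened at O1–C2 and C2–C3 to enaminone 13 and so to acetophenone 12, the 4-O-methyl ether of commercial 11. Stannane 19 comes from acetylide 18, made by double elimination from chloroacetal 17.

## Alternatives that were turned down

**Alternative 1:** Ring C is cut at C5'–C6' and C1'–C2' into the oxygenated diene 1,3-dimethoxy-1-(trimethylsilyloxy)buta-1,3-diene A3 and the alkynylchromone A2.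
- Forward step: [4+2] addition of A3 across the alkyne of A2 and elimination of the acetal methoxy group would give phenol A1, with the 2'-OH free, the 4'-OMe in place and a silyloxyethyl arm on C6'.
- For: this is a normal-demand Diels–Alder benzannulation of a known reaction class, it should run well below 100 °C, and A2 would come from 16 by a Sonogashira coupling with a stable terminal alkyne. On precedent and on handling it is stronger than the chosen key step.
- Against: the alkyne of A2 is activated only vinylogously and carries an alkyl group at the carbon that the nucleophilic terminus of A3 must attack, while chromone C2 offers a competing Michael site. Ring D is absent from A1, so desilylation, two oxidations, activation, homologation with 5, thermolysis and protecting-group changes follow, all on the complete chromone and partly under basic enolate conditions.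
- Comparison: the chosen strategy accepts a less precedented cycloaddition and in return brings ring D in complete, so that only the deprotection follows the key step.

**Alternative 2:** Ring C is kept and its two ortho carbon substituents are introduced together by cutting C6'–CH2 and C1'–C(acyl).
- Forward step: fluoride releases 3,5-dimethoxybenzyne A7 from silyl triflate A5, and A7 inserts into the bond between the ketone carbon and the central CH2 of methyl acetoacetate A6 to give keto ester A4.
- For: the insertion is a known reaction type under mild conditions, and A6 is a bulk chemical. The methoxy group next to the aryne sends the carbon nucleophile to the distal aryne carbon, so the regiochemistry is right. In precedent it is clearly stronger than the chosen key step.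
- Against: no ring of 23 is closed. A4 has two acidic sites placed to condense with each other in an intramolecular Claisen reaction that would close an unwanted second carbocycle. The chromone would have to come from a Claisen condensation in which this hindered aryl methyl ketone is the nucleophile and a hindered ring A acyl donor the electrophile, the reverse of the usual polarity. Ring D must again be built from the ester, and A5 itself takes several steps.
- Comparison: the route would run to well over twelve linear steps, whereas the chosen plan forms ring C and both its flanking bonds in one step from two short branches.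

**Alternative 3:** Ring B is cut at C4a–C4, C4–C3 and O1–C2.
- Forward step: zerovalent palladium joins iodoresorcinol A8, a carbonyl group from the gas phase and arylacetylene A9 to an ynone, and the ortho hydroxyl adds 6-endo to give chromone A10.
- For: carbonylative annulation of ortho-iodophenols with terminal alkynes is a known reaction type, the position of the iodide fixes the chromone regiochemistry, and rings A and C are joined late. In convergence on the chromone and in precedent it is at least as strong as the chosen plan.
- Against: the iodide of A8 lies between a hydroxyl and a methyl group, so oxidative addition and carbonyl insertion are slow, and direct alkynylation without carbonyl insertion, followed by five-membered ring closure, competes. 5-exo closure of the ynone, which would contract ring B, competes with 6-endo closure. A9 is a di-ortho-substituted alkyne that needs several steps. Ring D still has to be grown from the ester of A10 in four or five steps on a base-sensitive chromone with a free phenol.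
- Comparison: the chosen strategy avoids all late chain extension, at the price of a cycloaddition without direct precedent.

Key step: step 11

## Route

Step 1
Reactants: 1 4-methoxy-6-methyl-2H-pyran-2-one
Product: 3 (4-methoxy-2-oxo-2H-pyran-6-yl)acetic acid, via 6-(lithiomethyl)-4-methoxy-2H-pyran-2-one 2 (not isolated)
Conditions: LiN(i-Pr)2 (1.1 equiv), THF, −78 °C; CO2 (excess), −78 → 0 °C; cold aq. HCl
Reagents that add atoms: carbon dioxide, O=C=O
Why: Lateral deprotonation of the 6-methyl group gives the extended dienolate 2, which is carboxylated at the exocyclic carbon; fast addition of excess CO2 limits proton transfer from the more acidic product, and the acid is kept cold because it is a vinylogous malonic half-acid.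

Step 2
Reactants: 3 (4-methoxy-2-oxo-2H-pyran-6-yl)acetic acid
Product: 4 (4-methoxy-2-oxo-2H-pyran-6-yl)acetyl chloride
Conditions: (COCl)2 (1.2 equiv), DMF (cat.), CH2Cl2, 0 → 23 °C; concentrated and used crude
Reagents that add atoms: oxalyl chloride, ClC(=O)C(=O)Cl
Why: Acid chloride formation through the chloroiminium salt under base-free conditions, which the methoxypyranone tolerates; without base, 4 should not go on to a ketene.

Step 3
Reactants: 4 (4-methoxy-2-oxo-2H-pyran-6-yl)acetyl chloride; 5 2,2,6-trimethyl-4H-1,3-dioxin-4-one
Product: 7 6-[3-(4-methoxy-2-oxo-2H-pyran-6-yl)-2-oxopropyl]-2,2-dimethyl-4H-1,3-dioxin-4-one, via lithium dienolate 6 (not isolated)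
Conditions: 5 (3 equiv), LiN(SiMe3)2 (3 equiv), THF, −78 °C; then 4, −78 °C; AcOH, −78 °C
Reagents that add atoms: none
Why: Claisen-type gamma-acylation of the dioxinone dienolate by an acid chloride, the usual entry to beta-keto dioxinones; three equivalents of 6 are used because 7 is deprotonated as it forms, and any ketene formed from 4 by proton loss should be captured by 6 at its central carbon to give the same enolate of 7.

Step 4
Reactants: 7 6-[3-(4-methoxy-2-oxo-2H-pyran-6-yl)-2-oxopropyl]-2,2-dimethyl-4H-1,3-dioxin-4-one
Product: 9 4-hydroxy-6-[(4-methoxy-2-oxo-2H-pyran-6-yl)methyl]-2H-pyran-2-one, via acylketene 8 (not isolated)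
Conditions: PhMe, 110 °C
Reagents that add atoms: none
Why: Thermal retro-[4+2] of the dioxinone releases acetone and acylketene 8, whose ketene carbon is attacked by the enol oxygen of the delta ketone (six-membered lactonization); this is the standard pyranone synthesis from beta-keto dioxinones.

Step 5
Reactants: 9 4-hydroxy-6-[(4-methoxy-2-oxo-2H-pyran-6-yl)methyl]-2H-pyran-2-one
Product: 10 6,6'-methylenebis(4-methoxy-2H-pyran-2-one)
Conditions: Me2SO4 (1.1 equiv), K2CO3 (1.5 equiv), acetone, 23 → 40 °C
Reagents that add atoms: dimethyl sulfate, COS(=O)(=O)OC
Why: O-Methylation of the pyranolate with a hard methylating agent should give the 4-methoxy-2-pyranone, as in the usual preparation of 1; base and reagent are kept near one equivalent so that the less acidic CH2 bridge is not methylated.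

Step 6
Reactants: 11 1-(2,4-dihydroxy-6-methylphenyl)ethanone
Product: 12 1-(2-hydroxy-4-methoxy-6-methylphenyl)ethanone
Conditions: Me2SO4 (1.05 equiv), K2CO3, acetone, 56 °C
Reagents that add atoms: dimethyl sulfate, COS(=O)(=O)OC
Why: Williamson methylation selective for the 4-hydroxyl, because the 2-hydroxyl is held in a hydrogen bond to the acetyl group and is less acidic and less nucleophilic.

Step 7
Reactants: 12 1-(2-hydroxy-4-methoxy-6-methylphenyl)ethanone
Product: 14 7-methoxy-5-methyl-4H-chromen-4-one, via enaminone 13 (not isolated)
Conditions: Me2NCH(OMe)2, PhMe, 100 °C; then conc. HCl, CH2Cl2, 23 °C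
Reagents that add atoms: N,N-dimethylformamide dimethyl acetal, COC(OC)N(C)C
Why: Condensation of the methyl ketone with the amide acetal gives enaminone 13; acid then brings about 6-endo addition of the phenol and loss of dimethylamine, the enaminone route to 2,3-unsubstituted chromones.

Step 8
Reactants: 14 7-methoxy-5-methyl-4H-chromen-4-one
Product: 16 2-iodo-7-methoxy-5-methyl-4H-chromen-4-one, via chromon-2-ylzinc chloride 15 (not isolated)
Conditions: TMPZnCl·LiCl (1.2 equiv; TMP = 2,2,6,6-tetramethylpiperidin-1-yl), THF, 25 °C; then I2 (1.3 equiv), 0 °C
Reagents that add atoms: iodine, II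
Why: Deprotonative zincation of chromones by the hindered zinc amide, without added Lewis acid, takes place at C2–H next to O1; the covalent C–Zn bond should not open ring B, the mild base should leave the 5-methyl group alone, and iodinolysis of 15 gives the 2-iodide.

Step 9
Reactants: 17 2-chloro-1,1-dimethoxyethane
Product: 19 tributyl(methoxyethynyl)stannane, via lithium methoxyacetylide 18 (not isolated)
Conditions: LiNEt2 (3.1 equiv, from Et2NH and n-BuLi), THF, 0 °C; then Bu3SnCl (1.0 equiv), −78 → 23 °C; distillation
Reagents that add atoms: tributyltin chloride, CCCC[Sn](Cl)(CCCC)CCCC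
Why: Two successive eliminations (of methoxide, then of chloride) and deprotonation turn the chloroacetal into the lithium alkoxyacetylide, the standard in situ route to alkoxyethynyllithium reagents; stannylation gives a distillable alkynylstannane free of secondary amine.

Step 10
Reactants: 16 2-iodo-7-methoxy-5-methyl-4H-chromen-4-one; 19 tributyl(methoxyethynyl)stannane
Product: 20 7-methoxy-2-(methoxyethynyl)-5-methyl-4H-chromen-4-one
Conditions: 19 (1.2 equiv), Pd(PPh3)4 (5 mol %), CuI (10 mol %), THF, 40 °C; chromatography on Et3N-deactivated silica
Reagents that add atoms: none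
Why: Stille coupling; oxidative addition of zerovalent palladium into the C–I bond of the beta-iodo enone is easy, alkynyl groups transfer fastest from tin, and the neutral amine-free medium protects the ynol ether, a coupling type established for alkoxyethynylstannanes.

Step 11
Reactants: 10 6,6'-methylenebis(4-methoxy-2H-pyran-2-one); 20 7-methoxy-2-(methoxyethynyl)-5-methyl-4H-chromen-4-one
Product: 22 2-{2,4-dimethoxy-6-[(4-methoxy-2-oxo-2H-pyran-6-yl)methyl]phenyl}-7-methoxy-5-methyl-4H-chromen-4-one, via bridged lactone adduct 21 (not isolated)
Conditions: 10 (3 equiv), PhMe, 4 Å MS, 150 °C, sealed tube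
Reagents that add atoms: none
Why: Proposed new method: the closest known reaction type is the thermal Diels–Alder addition of 2-pyranones to alkynes and to ketene acetals with loss of carbon dioxide to give benzenes, which has not been shown for a 4-alkoxy-2-pyranone with a donor–acceptor ynol ether. One pyranone ring of 10 acts as the diene through C3–C6; its C3 (alpha to the lactone carbonyl, beta to the methoxy group) is the nucleophilic terminus and should bond to the methoxy-bearing alkyne carbon of 20, which is electrophilic both as an ynol ether carbon and as the delta carbon of the chromone vinylogous system, while pyranone C6 bonds to the chromone-bearing carbon, so the addition is expected to be polar and asynchronous with C2'–C3' formed ahead of C1'–C6'. Adduct 21 should then lose carbon dioxide by retro-[4+2], which is fast for a bicyclo[2.2.2]octadiene lactone because a benzene ring results, so ring C is closed by intermolecular cycloaddition followed by cycloreversion and not by a cyclization. No stereocenter remains: the two bridgeheads of 21 form as a racemic pair fixed by the bicycle and both become aromatic carbons. The step needs regioselectivity, which rests on the matched polarization of diene and alkyne, and single addition, which rests on the excess of 10 and the equivalence of its two rings; the untouched ring becomes ring D. The O-methyl group has no beta hydrogen, so the retro-ene fragmentation that destroys O-ethyl ynol ethers near 120 °C cannot occur.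

Step 12
Reactants: 22 2-{2,4-dimethoxy-6-[(4-methoxy-2-oxo-2H-pyran-6-yl)methyl]phenyl}-7-methoxy-5-methyl-4H-chromen-4-one
Product: 23 2-{2,4-dihydroxy-6-[(4-hydroxy-2-oxo-2H-pyran-6-yl)methyl]phenyl}-7-hydroxy-5-methyl-4H-chromen-4-one
Conditions: BBr3 (10 equiv), CH2Cl2, −78 → 23 °C; then MeOH, H2O
Reagents that add atoms: none
Why: Lewis-acid ether cleavage of the three aryl methyl ethers and of the vinylogous methyl ester of ring D by bromide attack on the boron-complexed O–CH3 groups; the lactone, the chromone and the CH2 bridge offer BBr3 no other point of attack, and the excess allows for complexation by the two carbonyl groups.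

## Compound list

1 | 4-methoxy-6-methyl-2H-pyran-2-one | COc1cc(C)oc(=O)c1 | starting material
2 | 6-(lithiomethyl)-4-methoxy-2H-pyran-2-one | [Li]Cc1cc(OC)cc(=O)o1 | intermediate
3 | (4-methoxy-2-oxo-2H-pyran-6-yl)acetic acid | COc1cc(CC(=O)O)oc(=O)c1 | intermediate
4 | (4-methoxy-2-oxo-2H-pyran-6-yl)acetyl chloride | COc1cc(CC(=O)Cl)oc(=O)c1 | intermediate
5 | 2,2,6-trimethyl-4H-1,3-dioxin-4-one | CC1=CC(=O)OC(C)(C)O1 | starting material
6 | lithium 2,2-dimethyl-6-methylidene-6H-1,3-dioxin-4-olate | [Li]OC1=CC(=C)OC(C)(C)O1 | intermediate
7 | 6-[3-(4-methoxy-2-oxo-2H-pyran-6-yl)-2-oxopropyl]-2,2-dimethyl-4H-1,3-dioxin-4-one | COc1cc(CC(=O)CC2=CC(=O)OC(C)(C)O2)oc(=O)c1 | intermediate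
8 | 6-(4-methoxy-2-oxo-2H-pyran-6-yl)-3,5-dioxohex-1-en-1-one (acylketene) | COc1cc(CC(=O)CC(=O)C=C=O)oc(=O)c1 | intermediate
9 | 4-hydroxy-6-[(4-methoxy-2-oxo-2H-pyran-6-yl)methyl]-2H-pyran-2-one | COc1cc(Cc2cc(O)cc(=O)o2)oc(=O)c1 | intermediate
10 | 6,6'-methylenebis(4-methoxy-2H-pyran-2-one) | COc1cc(Cc2cc(OC)cc(=O)o2)oc(=O)c1 | intermediate
11 | 1-(2,4-dihydroxy-6-methylphenyl)ethanone | CC(=O)c1c(C)cc(O)cc1O | starting material
12 | 1-(2-hydroxy-4-methoxy-6-methylphenyl)ethanone | CC(=O)c1c(C)cc(OC)cc1O | intermediate
13 | (E)-3-(dimethylamino)-1-(2-hydroxy-4-methoxy-6-methylphenyl)prop-2-en-1-one | CN(C)/C=C/C(=O)c1c(C)cc(OC)cc1O | intermediate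
14 | 7-methoxy-5-methyl-4H-chromen-4-one | Cc1cc(OC)cc2occc(=O)c12 | intermediate
15 | chlorido(7-methoxy-5-methyl-4-oxo-4H-chromen-2-yl)zinc | Cc1cc(OC)cc2oc([Zn]Cl)cc(=O)c12 | intermediate
16 | 2-iodo-7-methoxy-5-methyl-4H-chromen-4-one | Cc1cc(OC)cc2oc(I)cc(=O)c12 | intermediate
17 | 2-chloro-1,1-dimethoxyethane | COC(OC)CCl | starting material
18 | lithium methoxyacetylide | [Li]C#COC | intermediate
19 | tributyl(methoxyethynyl)stannane | CCCC[Sn](CCCC)(CCCC)C#COC | intermediate
20 | 7-methoxy-2-(methoxyethynyl)-5-methyl-4H-chromen-4-one | COC#Cc1cc(=O)c2c(C)cc(OC)cc2o1 | intermediate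
21 | racemic 5,8-dimethoxy-7-(7-methoxy-5-methyl-4-oxo-4H-chromen-2-yl)-1-[(4-methoxy-2-oxo-2H-pyran-6-yl)methyl]-2-oxabicyclo[2.2.2]octa-5,7-dien-3-one (one enantiomer drawn; the relative configuration of the bridgeheads is fixed by the bicycle) | O=C1O[C@@]2(CC3=CC(OC)=CC(=O)O3)C=C(OC)[C@@H]1C(OC)=C2c1cc(=O)c2c(C)cc(OC)cc2o1 | intermediate
22 | 2-{2,4-dimethoxy-6-[(4-methoxy-2-oxo-2H-pyran-6-yl)methyl]phenyl}-7-methoxy-5-methyl-4H-chromen-4-one | Cc1cc(OC)cc2oc(-c3c(OC)cc(OC)cc3Cc3cc(OC)cc(=O)o3)cc(=O)c12 | intermediate
23 | 2-{2,4-dihydroxy-6-[(4-hydroxy-2-oxo-2H-pyran-6-yl)methyl]phenyl}-7-hydroxy-5-methyl-4H-chromen-4-one | Cc1cc(O)cc2oc(-c3c(O)cc(O)cc3Cc3cc(O)cc(=O)o3)cc(=O)c12 | target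

## Step count and risks

Total step count: 12. Longest linear sequence: 7 steps (steps 1, 2, 3, 4, 5, 11, 12).

**Step 11 (key step).** The electron-rich pyranone may add too slowly to an alkyne that carries a donor, so that thermal oligomerization of 20 or its hydration by traces of water takes over. The first C–C bond may also form and the dipolar intermediate then collapse by proton transfer instead of closing the ring, and a second cycloaddition on the remaining pyranone ring of 22 is possible if 10 is not kept in excess.

The fallback uses only known reaction types and makes the C2–C1' bond by cross-coupling instead. It sets out from 14 (through its zinc reagent 15) and from 5, and it returns at 22. 2-(3,5-Dimethoxyphenyl)acetic acid F1 would be iodinated with N-iodosuccinimide in MeCN at the ring position between the side chain and a methoxy group to give 2-(2-iodo-3,5-dimethoxyphenyl)acetic acid F2. Treatment of F2 with (COCl)2 would give 2-(2-iodo-3,5-dimethoxyphenyl)acetyl chloride F3. F3 would acylate dienolate 6 (from 5 and LiN(SiMe3)2) to give 6-[3-(2-iodo-3,5-dimethoxyphenyl)-2-oxopropyl]-2,2-dimethyl-4H-1,3-dioxin-4-one F4. F4 in toluene at 110 °C would give 4-hydroxy-6-[(2-iodo-3,5-dimethoxyphenyl)methyl]-2H-pyran-2-one F5, and Me2SO4 with K2CO3 would turn F5 into 6-[(2-iodo-3,5-dimethoxyphenyl)methyl]-4-methoxy-2H-pyran-2-one F6. Negishi coupling of F6 with 15 (Pd(OAc)2, 2-dicyclohexylphosphino-2',6'-dimethoxybiphenyl, THF, 50 °C), a known way to 2-arylchromones, should then give 22.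

**Step 3.** Proton transfer from the doubly activated CH2 group of 4 to the basic dienolate, O-acylation, or a second acylation of the product enolate may erode the yield. The fallback replaces the basic enolate by a neutral silyl dienol ether; it sets out from 4 and returns at 9. Acid chloride 4 would be treated without base in CH2Cl2 (−78 → 20 °C) with 1-methoxy-1,3-bis(trimethylsilyloxy)buta-1,3-diene F7, which reacts at its terminal carbon. Aqueous work-up should give methyl 6-(4-methoxy-2-oxo-2H-pyran-6-yl)-3,5-dioxohexanoate F8, which 1,8-diazabicyclo[5.4.0]undec-7-ene in toluene should lactonize to 9.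

**Step 8.** Metalation may occur at C3 or at the 5-methyl group instead of C2, or the C2-metalated chromone may open ring B by beta-elimination of the phenoxide. The fallback builds the C2 leaving group during ring formation; it sets out from 12, uses 19, and returns at 20. Acetophenone 12 would be condensed with CS2 and KOt-Bu to 4-hydroxy-7-methoxy-5-methyl-2H-chromene-2-thione F9. S-Methylation with MeI and K2CO3 gives 7-methoxy-5-methyl-2-(methylsulfanyl)-4H-chromen-4-one F10. A Liebeskind–Srogl-type coupling of this vinylogous thioester with 19 (Pd(PPh3)4, copper thiophene-2-carboxylate CuO2CC4H3S, THF, 50 °C) should give 20.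

**Step 12.** Cleavage of four ethers may stop at partly demethylated boron complexes that precipitate, or the strong Lewis acid may promote attack of ring D on chromone C2. The fallback uses nucleophilic dealkylation in two stages; it sets out from 22 and returns at 23. LiI in refluxing ethyl acetate should remove only the vinylogous ester methyl group by SN2 attack and give 2-{6-[(4-hydroxy-2-oxo-2H-pyran-6-yl)methyl]-2,4-dimethoxyphenyl}-7-methoxy-5-methyl-4H-chromen-4-one F11 as its pyranolate. The negative charge then shields ring D while NaSEt in DMF at 110 °C cleaves the three aryl methyl ethers, and acidification should give 23.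

## Further compounds

F1 | step 11 | 2-(3,5-dimethoxyphenyl)acetic acid | COc1cc(CC(=O)O)cc(OC)c1
F2 | step 11 | 2-(2-iodo-3,5-dimethoxyphenyl)acetic acid | COc1cc(CC(=O)O)c(I)c(OC)c1
F3 | step 11 | 2-(2-iodo-3,5-dimethoxyphenyl)acetyl chloride | COc1cc(CC(=O)Cl)c(I)c(OC)c1
F4 | step 11 | 6-[3-(2-iodo-3,5-dimethoxyphenyl)-2-oxopropyl]-2,2-dimethyl-4H-1,3-dioxin-4-one | COc1cc(CC(=O)CC2=CC(=O)OC(C)(C)O2)c(I)c(OC)c1
F5 | step 11 | 4-hydroxy-6-[(2-iodo-3,5-dimethoxyphenyl)methyl]-2H-pyran-2-one | COc1cc(Cc2cc(O)cc(=O)o2)c(I)c(OC)c1
F6 | step 11 | 6-[(2-iodo-3,5-dimethoxyphenyl)methyl]-4-methoxy-2H-pyran-2-one | COc1cc(Cc2cc(OC)cc(=O)o2)c(I)c(OC)c1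
F7 | step 3 | 1-methoxy-1,3-bis(trimethylsilyloxy)buta-1,3-diene (enol ether geometry not specified, lost in the product) | COC(=CC(=C)O[Si](C)(C)C)O[Si](C)(C)C
F8 | step 3 | methyl 6-(4-methoxy-2-oxo-2H-pyran-6-yl)-3,5-dioxohexanoate | COC(=O)CC(=O)CC(=O)Cc1cc(OC)cc(=O)o1
F9 | step 8 | 4-hydroxy-7-methoxy-5-methyl-2H-chromene-2-thione | Cc1cc(OC)cc2oc(=S)cc(O)c12
F10 | step 8 | 7-methoxy-5-methyl-2-(methylsulfanyl)-4H-chromen-4-one | CSc1cc(=O)c2c(C)cc(OC)cc2o1
F11 | step 12 | 2-{6-[(4-hydroxy-2-oxo-2H-pyran-6-yl)methyl]-2,4-dimethoxyphenyl}-7-methoxy-5-methyl-4H-chromen-4-one | Cc1cc(OC)cc2oc(-c3c(OC)cc(OC)cc3Cc3cc(O)cc(=O)o3)cc(=O)c12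
A1 | alternative 1 | 2-{2-[2-(tert-butyldimethylsilyloxy)ethyl]-6-hydroxy-4-methoxyphenyl}-7-methoxy-5-methyl-4H-chromen-4-one | Cc1cc(OC)cc2oc(-c3c(O)cc(OC)cc3CCO[Si](C)(C)C(C)(C)C)cc(=O)c12
A2 | alternative 1 | 2-[4-(tert-butyldimethylsilyloxy)but-1-yn-1-yl]-7-methoxy-5-methyl-4H-chromen-4-one | Cc1cc(OC)cc2oc(C#CCCO[Si](C)(C)C(C)(C)C)cc(=O)c12
A3 | alternative 1 | 1,3-dimethoxy-1-(trimethylsilyloxy)buta-1,3-diene (geometry not specified) | COC(=C)C=C(OC)O[Si](C)(C)C
A4 | alternative 2 | methyl 2-(2-acetyl-3,5-dimethoxyphenyl)acetate | COC(=O)Cc1cc(OC)cc(OC)c1C(C)=O
A5 | alternative 2 | 3,5-dimethoxy-2-(trimethylsilyl)phenyl trifluoromethanesulfonate | COc1cc(OC)c([Si](C)(C)C)c(OS(=O)(=O)C(F)(F)F)c1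
A6 | alternative 2 | methyl acetoacetate (methyl 3-oxobutanoate) | COC(=O)CC(C)=O
A7 | alternative 2 | 3,5-dimethoxybenzyne (1,2-didehydro-3,5-dimethoxybenzene) | COC1=CC(OC)=CC#C1
A8 | alternative 3 | 4-iodo-5-methylbenzene-1,3-diol | Cc1cc(O)cc(O)c1I
A9 | alternative 3 | methyl 2-(2-ethynyl-3,5-dimethoxyphenyl)acetate | COC(=O)Cc1cc(OC)cc(OC)c1C#C
A10 | alternative 3 | methyl 2-[2-(7-hydroxy-5-methyl-4-oxochromen-2-yl)-3,5-dimethoxyphenyl]acetate | COC(=O)Cc1cc(OC)cc(OC)c1-c1cc(=O)c2c(C)cc(O)cc2o1
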